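Cycloshizukaol A is cut at its two C11–C15′ bonds into identical lindenane halves, and each half at C5–C6 and C9–C10. The key step exploits the cyclohexenone ring C5–C10 (C8 ketone, C6=C7 alkene) fused at C5–C10 to the cyclopropane-bearing five-membered ring. A Diels–Alder reaction of a racemic 2-substituted 1-methoxy-3-silyloxy diene (C6–C9 plus the C11 ester arm) with enantiopure (1S,5R)-4-methylbicyclo[3.1.0]hex-3-en-2-one builds this ring and the C10 quaternary centre at once. The activating C4 ketone then becomes the C4=C5 alkene carrying C15. C9 oxygenation, C15 bromination and head-to-tail cyclodimerisation through C11 complete the 12-membered ring.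

Key step: step 8

Remark: lindenane numbering is used (cyclopropane C1–C2–C3; five-membered ring C1, C3, C4, C5, C10; six-membered ring C5–C10; C14 on C10; C15 on C4; C11 with methyl C13 and ester C12 on C7). Diene 13 is racemic at C11, so 14–21 are 1:1 C11 epimer pairs; this is harmless because C11 is planarised in step 13.

Step 1
Reactants: 1 (S)-epichlorohydrin; 2 but-2-enylmagnesium chloride
Product: 3 (2S)-1-chloro-4-methylhex-5-en-2-ol (both C4 epimers)
Conditions: THF, −40 to 0 °C (no copper); aq NH4Cl
Reagents that add atoms: none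
Why: Grignard opening of the epoxide at its CH2 terminus, the allylic reagent reacting through its γ-carbon (SE2′) to give the branched 2-methylbut-3-enyl chain; the C–O stereocentre of 1 is untouched and the methyl-bearing centre (later C10) needs no control because it becomes sp2 in step 4.

Step 2
Reactants: 3
Product: 5 (1S,2S,5S)-4-methylbicyclo[3.1.0]hexan-2-ol (both C4 epimers), via epoxide 4 (not isolated)
Conditions: LiTMP (3 equiv), MTBE, −78 to 0 °C
Reagents that add atoms: none
Why: Intramolecular cyclopropanation of an α-lithiated epoxide: the alkoxide first closes to the (S)-epoxide, trans-lithiation gives a carbenoid that adds to the tethered alkene, and the carbinol centre thereby fixes both bridgeheads (OH trans to the cyclopropane CH2) for either C4 epimer.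

Step 3
Reactants: 5
Product: 6 (1S,5S)-4-methylbicyclo[3.1.0]hexan-2-one (both C4 epimers)
Conditions: TEMPO (cat.), NaOCl, KBr, NaHCO3, CH2Cl2/H2O, 0 °C
Reagents that add atoms: none
Why: TEMPO/hypochlorite oxidation of a secondary alcohol under buffered conditions that leave the cyclopropane and both bridgehead centres alone.

Step 4
Reactants: 6
Product: 8 (1S,5R)-4-methylbicyclo[3.1.0]hex-3-en-2-one, via silyl enol ether 7 (not isolated)
Conditions: LiHMDS, TMSCl, THF, −78 °C; then Pd(OAc)2 (10 mol%), O2, DMSO, rt
Reagents that add atoms: none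
Why: Saegusa–Ito dehydrogenation; enolisation can only go toward the CH2 because the other α-carbon is a cyclopropane bridgehead, and both C4 epimers converge on one enantiopure enone.

Step 5
Reactants: 9 methyl (E)-4-oxopent-2-enoate
Product: 10 methyl 2-methyl-4-(trimethylsilyloxy)pent-3-enoate (racemic)
Conditions: Me2CuLi, TMSCl, THF, −78 °C
Reagents that add atoms: lithium dimethylcuprate [Li+].C[Cu-]C; chlorotrimethylsilane C[Si](C)(C)Cl
Why: Cuprate conjugate addition with in situ silylation: methyl adds β to the ketone (α to the ester) and installs C13, so the ketone enolate is trapped only toward C7, which a direct formylation of the saturated keto ester could not guarantee.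

Step 6
Reactants: 10
Product: 12 methyl (3E)-3-(methoxymethylidene)-2-methyl-4-oxopentanoate (racemic), via keto acetal 11 (not isolated)
Conditions: HC(OMe)3, TMSOTf (5 mol%), CH2Cl2, −78 °C; then TsOH (cat.), PhMe, 60 °C
Reagents that add atoms: trimethyl orthoformate COC(OC)OC
Why: Mukaiyama-type addition of the enol silane to the dimethoxycarbenium ion places C6 on C7, and acid-catalysed loss of methanol gives the thermodynamically preferred E β-methoxy enone.

Step 7
Reactants: 12
Product: 13 methyl (3E)-4-(tert-butyldimethylsilyloxy)-3-(methoxymethylidene)-2-methylpent-4-enoate (racemic)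
Conditions: TBSOTf, Et3N, Et2O, 0 °C
Reagents that add atoms: tert-butyldimethylsilyl triflate CC(C)(C)[Si](C)(C)OS(=O)(=O)C(F)(F)F
Why: Soft enolisation (silyl triflate/amine) of the vinylogous ester removes a proton only from the acetyl methyl, since the ester α-CH is not acidified by O-silylation; the E enol ether geometry is kept.

Step 8
Reactants: 8 (1S,5R)-4-methylbicyclo[3.1.0]hex-3-en-2-one; 13 methyl (3E)-4-(tert-butyldimethylsilyloxy)-3-(methoxymethylidene)-2-methylpent-4-enoate
Product: 15 methyl (1R,3S,5S,10S)-4,8-dioxo-15-norlinden-6-en-12-oate (both C11 epimers), via cycloadduct 14 (not isolated)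
Conditions: 13 (2 equiv), CH2Cl2, 13 kbar, 30 °C; then TFA, CH2Cl2, 0 °C
Reagents that add atoms: none
Why: A normal-electron-demand [4+2] cycloaddition in which the unsubstituted diene terminus C9 bonds to the enone β-carbon C10 and the methoxy-bearing C6 to C5, both suprafacially; TFA then cleaves the silyl enol ether of 14 to the C8 ketone and eliminates methanol to the C6=C7 enone. The closest known reaction type is the high-pressure Diels–Alder reaction of 1-alkoxy-3-silyloxy dienes with β-alkyl cycloalkenones that creates angular quaternary centres. The six-membered ring C5–C10 is closed by the concerted cycloaddition itself, as a cis-fused ring. C10 is set by approach of the diene to the convex face of the bicycle, anti to the cyclopropane CH2 (C2), which leaves C14 syn to C2; C5 follows from the suprafacial addition and is erased in step 9. Regiochemistry is secured by the 1-OMe/3-OSi polarisation of the diene, no endo/exo control is needed because C6 loses its methoxy group, and C11 forms as both epimers. Pressure is chosen over Lewis acids because acids would open the cyclopropyl enone and destroy the diene, while ring strain already makes this β,β-disubstituted enone a good acceptor.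

Step 9
Reactants: 15
Product: 16 methyl (1R,3S,10S)-8-oxo-4-(trifluoromethylsulfonyloxy)-15-norlindena-4,6-dien-12-oate
Conditions: KHMDS (1.0 equiv), THF, −78 °C; then PhNTf2, −78 to 0 °C
Reagents that add atoms: N-phenylbis(trifluoromethanesulfonimide) O=S(=O)(N(c1ccccc1)S(=O)(=O)C(F)(F)F)C(F)(F)F
Why: Enol triflate formation from a vinylogous 1,3-diketone: one equivalent of base removes only C5–H (α to C4=O and γ to the C8 enone), and the bulky sulfonimide should take the C4 oxygen because the C8 oxygen is screened by the branched C11 substituent on C7.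

Step 10
Reactants: 16
Product: 18 methyl (1R,3S,9S,10S)-9-(tert-butyldimethylsilyloxy)-8-oxo-4-(trifluoromethylsulfonyloxy)-15-norlindena-4,6-dien-12-oate, via silyl dienol ether 17 (not isolated)
Conditions: TBSOTf, i-Pr2NEt, CH2Cl2, −78 to −20 °C; then DMDO, acetone/CH2Cl2, −78 to 0 °C
Reagents that add atoms: tert-butyldimethylsilyl triflate CC(C)(C)[Si](C)(C)OS(=O)(=O)C(F)(F)F; dimethyldioxirane CC1(C)OO1
Why: Rubottom oxidation after soft enolisation: with C4 carrying OTf the O-silylated ketone can lose a proton only from C9, DMDO epoxidises the electron-rich C8=C9 enol ether and a 1,4-silyl shift gives the 9-silyloxy ketone; attack anti to the axial C14 should give mainly the 9α epimer drawn, and either epimer serves because C9 is equilibrated in step 14.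

Step 11
Reactants: 18
Product: 19 methyl (1R,3S,9S,10S)-9-(tert-butyldimethylsilyloxy)-8-oxolindena-4,6-dien-12-oate
Conditions: MeZnCl, Pd(PPh3)4 (5 mol%), THF, 0 °C to rt
Reagents that add atoms: methylzinc chloride C[Zn]Cl
Why: Negishi coupling of the vinylogous acyl triflate installs C15; oxidative addition at C4–OTf is fast and the organozinc leaves the ketone, ester and silyl ether untouched.

Step 12
Reactants: 19
Product: 21 methyl (1R,3S,9S,10S)-15-bromo-9-(tert-butyldimethylsilyloxy)-8-oxolindena-4,6-dien-12-oate, via trienol silyl ether 20 (not isolated)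
Conditions: TMSOTf, i-Pr2NEt, CH2Cl2, −78 to −20 °C; then NBS, THF, −78 °C; cold NaHCO3/Na2S2O3 quench
Reagents that add atoms: N-bromosuccinimide BrN1C(=O)CCC1=O
Why: Vinylogous bromination of an extended silyl enol ether: thermodynamic soft enolisation removes a C15 proton to give the fully conjugated C15=C4–C5=C6–C7=C8(OSi) triene, and NBS attacks its unhindered terminus C15 because C5 and C7 are fully substituted.

Step 13
Reactants: 21 (two molecules)
Product: 24 9,9′-di-epi-cycloshizukaol A 9,9′-bis(tert-butyldimethylsilyl) ether, via triene 22 (not isolated), via seco-bromide 23 (not isolated)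
Conditions: Cs2CO3 (3 equiv), Bu4NBr (1 equiv), DMF, 2 mM, 0 °C to rt, dark
Reagents that add atoms: none
Why: Proposed new method: deprotonation at C11 (ester α-CH conjugated with the C6=C7–C5=C4 diene) triggers vinylogous E1cB loss of bromide to the cross-conjugated triene 22; bromide adds back at C15 to regenerate the bromo dienolate, whose C11 adds to C15′ of a second triene (1,8-addition, or direct SN2 on unreacted 21) to give the enolate of 23, which closes the 12-membered ring by intramolecular SN2 at the allylic C15–Br. The two dienone decks can stack only on their open α-faces (anti to C14 and C2) with each ester syn to its C8 carbonyl (Cs-bridged), and this geometry gives (R) at both C11. The closest known reaction types are the 1,6-elimination/cyclodimerisation of p-xylylene precursors to [2.2]paracyclophanes and the intramolecular allylic alkylation of ester enolates used for macrocyclisation.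

Step 14
Reactants: 24
Product: 26 cycloshizukaol A, via 9-epimeric diol 25 (not isolated)
Conditions: Et3N·3HF, MeCN, rt; then DBU (0.2 equiv), MeOH, rt, Ar
Reagents that add atoms: none
Why: Fluoride desilylation followed by base-mediated α-ketol epimerisation through the C8/C9 enediol: reprotonation of C9 anti to the axial C14 and the hydrogen bond of the equatorial 9-OH to C8=O both favour the 9β-alcohols (9R) of the target, while the quaternary C10 and C11 centres cannot epimerise.

Compound list
1 | (S)-epichlorohydrin | ClC[C@@H]1CO1 | starting material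
2 | but-2-enylmagnesium chloride (THF solution) | C/C=C/C[Mg]Cl | starting material
3 | (2S)-1-chloro-4-methylhex-5-en-2-ol (C4 epimers) | ClC[C@@H](O)CC(C)C=C | intermediate
4 | (2S)-2-(2-methylbut-3-enyl)oxirane (not isolated) | C1[C@@H](O1)CC(C)C=C | intermediate
5 | (1S,2S,5S)-4-methylbicyclo[3.1.0]hexan-2-ol (C4 epimers; OH trans to cyclopropane CH2) | CC1C[C@H](O)[C@H]2C[C@@H]12 | intermediate
6 | (1S,5S)-4-methylbicyclo[3.1.0]hexan-2-one (C4 epimers) | CC1CC(=O)[C@H]2C[C@@H]12 | intermediate
7 | C2–C3 trimethylsilyl enol ether of 6 (not isolated) | CC1C=C(O[Si](C)(C)C)[C@H]2C[C@@H]12 | intermediate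
8 | (1S,5R)-4-methylbicyclo[3.1.0]hex-3-en-2-one (dienophile) | CC1=CC(=O)[C@H]2C[C@@H]12 | intermediate
9 | methyl (E)-4-oxopent-2-enoate | COC(=O)/C=C/C(C)=O | starting material
10 | methyl 2-methyl-4-(trimethylsilyloxy)pent-3-enoate (racemic) | COC(=O)C(C)C=C(C)O[Si](C)(C)C | intermediate
11 | methyl 3-(dimethoxymethyl)-2-methyl-4-oxopentanoate (not isolated) | COC(OC)C(C(C)=O)C(C)C(=O)OC | intermediate
12 | methyl (3E)-3-(methoxymethylidene)-2-methyl-4-oxopentanoate (racemic) | CO/C=C(/C(C)=O)C(C)C(=O)OC | intermediate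
13 | methyl (3E)-4-(tert-butyldimethylsilyloxy)-3-(methoxymethylidene)-2-methylpent-4-enoate (racemic diene) | CO/C=C(/C(=C)O[Si](C)(C)C(C)(C)C)C(C)C(=O)OC | intermediate
14 | cycloadduct: cis-fused C4 ketone with 6-OMe and C7=C8 silyl enol ether (C6 and C11 epimers; not isolated) | O=C1[C@H]2C(OC)C(C(C)C(=O)OC)=C(O[Si](C)(C)C(C)(C)C)C[C@@]2(C)[C@@H]2C[C@H]12 | intermediate
15 | methyl (1R,3S,5S,10S)-4,8-dioxo-15-norlinden-6-en-12-oate (tricyclic ene-dione; C11 epimers) | O=C1[C@H]2C=C(C(C)C(=O)OC)C(=O)C[C@@]2(C)[C@@H]2C[C@H]12 | intermediate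
16 | methyl (1R,3S,10S)-8-oxo-4-(trifluoromethylsulfonyloxy)-15-norlindena-4,6-dien-12-oate | FC(F)(F)S(=O)(=O)OC2=C3C=C(C(=O)C[C@@]3(C)[C@@H]3C[C@H]23)C(C)C(=O)OC | intermediate
17 | 8-O-TBS dienol ether of 16 (C8=C9; not isolated) | FC(F)(F)S(=O)(=O)OC2=C3C=C(C(O[Si](C)(C)C(C)(C)C)=C[C@@]3(C)[C@@H]3C[C@H]23)C(C)C(=O)OC | intermediate
18 | methyl (1R,3S,9S,10S)-9-(tert-butyldimethylsilyloxy)-8-oxo-4-(trifluoromethylsulfonyloxy)-15-norlindena-4,6-dien-12-oate (9α-OTBS, trans to C14) | FC(F)(F)S(=O)(=O)OC2=C3C=C(C(=O)[C@@H](O[Si](C)(C)C(C)(C)C)[C@@]3(C)[C@@H]3C[C@H]23)C(C)C(=O)OC | intermediate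
19 | methyl (1R,3S,9S,10S)-9-(tert-butyldimethylsilyloxy)-8-oxolindena-4,6-dien-12-oate | CC2=C3C=C(C(=O)[C@@H](O[Si](C)(C)C(C)(C)C)[C@@]3(C)[C@@H]3C[C@H]23)C(C)C(=O)OC | intermediate
20 | methyl 9-(tert-butyldimethylsilyloxy)-8-(trimethylsilyloxy)lindena-4(15),5,7-trien-12-oate (not isolated) | C=C2C3=CC(C(C)C(=O)OC)=C(O[Si](C)(C)C)[C@@H](O[Si](C)(C)C(C)(C)C)[C@@]3(C)[C@@H]3C[C@H]23 | intermediate
21 | methyl (1R,3S,9S,10S)-15-bromo-9-(tert-butyldimethylsilyloxy)-8-oxolindena-4,6-dien-12-oate | BrCC2=C3C=C(C(=O)[C@@H](O[Si](C)(C)C(C)(C)C)[C@@]3(C)[C@@H]3C[C@H]23)C(C)C(=O)OC | intermediate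
22 | methyl (1R,3S,9S,10S)-9-(tert-butyldimethylsilyloxy)-8-oxolindena-4(15),5,7(11)-trien-12-oate (C7=C11 geometry not fixed; not isolated) | C=C2C3=CC(=C(C)C(=O)OC)C(=O)[C@@H](O[Si](C)(C)C(C)(C)C)[C@@]3(C)[C@@H]3C[C@H]23 | intermediate
23 | seco-bromide: 21 whose C11 (R) carries C15′H2 of a second unit that keeps its C11′–H (not isolated) | BrCC2=C3C=C(C(=O)[C@@H](O[Si](C)(C)C(C)(C)C)[C@@]3(C)[C@@H]3C[C@H]23)[C@](C)(C(=O)OC)CC4=C5C=C(C(=O)[C@@H](O[Si](C)(C)C(C)(C)C)[C@@]5(C)[C@@H]5C[C@H]45)C(C)C(=O)OC | intermediate
24 | 9,9′-di-epi-cycloshizukaol A 9,9′-bis(tert-butyldimethylsilyl) ether (1R,3S,9S,10S,11R in each half) | COC(=O)[C@]1(C)CC2=C3C=C(C(=O)[C@@H](O[Si](C)(C)C(C)(C)C)[C@@]3(C)[C@@H]3C[C@H]23)[C@](C)(C(=O)OC)CC2=C3C=C1C(=O)[C@@H](O[Si](C)(C)C(C)(C)C)[C@@]3(C)[C@@H]1C[C@H]21 | intermediate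
25 | 9,9′-di-epi-cycloshizukaol A (not isolated) | COC(=O)[C@]1(C)CC2=C3C=C(C(=O)[C@@H](O)[C@@]3(C)[C@@H]3C[C@H]23)[C@](C)(C(=O)OC)CC2=C3C=C1C(=O)[C@@H](O)[C@@]3(C)[C@@H]1C[C@H]21 | intermediate
26 | cycloshizukaol A (1R,3S,9R,10S,11R in each half) | COC(=O)[C@]1(C)CC2=C3C=C(C(=O)[C@H](O)[C@@]3(C)[C@@H]3C[C@H]23)[C@](C)(C(=O)OC)CC2=C3C=C1C(=O)[C@H](O)[C@@]3(C)[C@@H]1C[C@H]21 | target

Total steps: 14. Longest linear sequence: 11 (steps 1–4, then 8–14); the diene arm (steps 5–7) joins at step 8.

Steps most likely to fail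

1. Step 13 (Proposed new method). The triene may be consumed by [4+2] self-dimerisation or anionic oligomerisation before the halide relay closes the ring, and the first, intermolecular C11–C15′ bond may form without facial control. Fallback with known chemistry, setting out from 18 (and using 21) and returning at 23 and then 24: Stille coupling of 18 with (tributylstannyl)methanol (Pd(PPh3)4, dioxane, 80 °C) would give the C15 alcohol F1, which is silylated (TESCl, imidazole) to the triethylsilyl ether F2. F2 has no leaving group on C15, so its C11 lithium enolate (LiHMDS, THF, −78 °C) can be alkylated with bromide 21 to the open dimer F3, whose C11 diastereomers are separated. Selective cleavage of the primary TES ether (PPTS, MeOH) gives the open-dimer alcohol F4, and an Appel reaction (CBr4, PPh3) gives 23 as an isolated compound. Its only remaining C11–H is removed (KHMDS, THF, 1 mM, −78 °C to rt) and the enolate closes the ring by intramolecular allylic alkylation to 24.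

2. Step 8. The β,β-disubstituted enone may not undergo cycloaddition before the diene is lost to desilylation or polymerisation. Fallback, setting out from 8 and 13 and returning at 15: a stepwise annulation. A Mukaiyama–Michael addition catalysed by a silyl triflimide (Tf2NH 5 mol%, CH2Cl2, −78 °C) joins C9 to C10 anti to C2 and, after aqueous work-up, should give the keto vinylogous ester F5. Base (t-BuOK, t-BuOH/THF, 0 °C) then forms the C5 enolate, which adds to C6 and expels methoxide to close the ring to 15.

3. Step 14. Equilibration of the two α-ketols may stop short of, or not favour, the 9β-alcohols. Fallback, setting out from 25 and returning at 26: oxidation with Dess–Martin periodinane to the bis(8,9-dione) F6 (not enolisable, C10 being quaternary), then NaBH4 (MeOH/CH2Cl2, −78 °C). Hydride reaches the C9 carbonyl anti to the axial C14, which sets 9β-OH kinetically.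

Further compounds
F1 | step 13 | methyl (1R,3S,9S,10S)-9-(tert-butyldimethylsilyloxy)-15-hydroxy-8-oxolindena-4,6-dien-12-oate | OCC2=C3C=C(C(=O)[C@@H](O[Si](C)(C)C(C)(C)C)[C@@]3(C)[C@@H]3C[C@H]23)C(C)C(=O)OC
F2 | step 13 | 15-O-triethylsilyl ether of F1 | CC[Si](CC)(CC)OCC2=C3C=C(C(=O)[C@@H](O[Si](C)(C)C(C)(C)C)[C@@]3(C)[C@@H]3C[C@H]23)C(C)C(=O)OC
F3 | step 13 | open dimer: F2 alkylated at C11 (R) by C15′ of 21 | CC[Si](CC)(CC)OCC2=C3C=C(C(=O)[C@@H](O[Si](C)(C)C(C)(C)C)[C@@]3(C)[C@@H]3C[C@H]23)[C@](C)(C(=O)OC)CC4=C5C=C(C(=O)[C@@H](O[Si](C)(C)C(C)(C)C)[C@@]5(C)[C@@H]5C[C@H]45)C(C)C(=O)OC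
F4 | step 13 | open-dimer C15 alcohol | OCC2=C3C=C(C(=O)[C@@H](O[Si](C)(C)C(C)(C)C)[C@@]3(C)[C@@H]3C[C@H]23)[C@](C)(C(=O)OC)CC4=C5C=C(C(=O)[C@@H](O[Si](C)(C)C(C)(C)C)[C@@]5(C)[C@@H]5C[C@H]45)C(C)C(=O)OC
F5 | step 8 | methyl (3E)-3-(methoxymethylidene)-2-methyl-5-(2-methyl-4-oxobicyclo[3.1.0]hexan-2-yl)-4-oxopentanoate (C9–C10 bond anti to C2) | O=C1C[C@@](C)(CC(=O)/C(=C/OC)C(C)C(=O)OC)[C@@H]2C[C@H]12
F6 | step 14 | 9,9′-didehydro-cycloshizukaol A (bis-8,9-dione) | COC(=O)[C@]1(C)CC2=C3C=C(C(=O)C(=O)[C@@]3(C)[C@@H]3C[C@H]23)[C@](C)(C(=O)OC)CC2=C3C=C1C(=O)C(=O)[C@@]3(C)[C@@H]1C[C@H]21
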